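The C4–C4a bond of the 2H-chromene is the disconnection on which the route rests. It joins the vinylic CH of the pyran (ring B) to the hexasubstituted benzene (ring A). A thermal aryl propargyl Claisen cascade makes this bond and ring B in one reagent-free operation, as the last step. It exploits the aryl ether oxygen O1 on C8a, whose only unsubstituted ortho carbon is C4a because C8 carries a hydroxyl, together with the gem-dimethyl carbon C2 and the C3=C4 alkene, which are stored as a 1,1-dimethylpropargyl ether. The precursor is the unprotected 2',5'-dihydroxy-6'-methoxydihydrochalcone carrying that ether on O4', built by Houben–Hoesch acylation, selective O-propargylation and Elbs oxidation.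

Key step: step 4

Remark: flemistrictin D is achiral and has no stereogenic element, so no stereocontrol is needed; primed locants refer to the dihydrochalcone ring that becomes ring A (C1' acyl carbon, C4' becomes C8a, C3' becomes C4a).

Step 1
Reactants: 1 5-methoxyresorcinol; 2 3-phenylpropanenitrile
Product: 4 1-(2,4-dihydroxy-6-methoxyphenyl)-3-phenylpropan-1-one, via ketiminium chloride 3 (not isolated)
Conditions: ZnCl2, HCl (g), Et2O, 0 °C to rt; then H2O, 100 °C
Reagents that add atoms: water, O
Why: Houben–Hoesch acylation, in which the nitrilium electrophile should attack mainly the ring carbon of 1 lying between OH and OMe and para to the second OH (two equivalent sites, against one site between the two hydroxyls), so that hydrolysis of ketiminium chloride 3 gives the 2',4'-dihydroxy-6'-methoxy ketone, the minor 2',6'-dihydroxy-4'-methoxy isomer being removed by chromatography.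

Step 2
Reactants: 4 1-(2,4-dihydroxy-6-methoxyphenyl)-3-phenylpropan-1-one; 5 3-chloro-3-methylbut-1-yne
Product: 6 1-[2-hydroxy-6-methoxy-4-(2-methylbut-3-yn-2-yloxy)phenyl]-3-phenylpropan-1-one
Conditions: DBU, CuCl2·2H2O (cat.), MeCN, 0 °C
Reagents that add atoms: none
Why: Copper-catalysed propargylic substitution of a tertiary propargylic chloride by a phenoxide (through a copper allenylidene) should alkylate only the 4'-OH, which is the most acidic phenol (para to the ketone) and the only one not tied up in the hydrogen bond to the carbonyl.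

Step 3
Reactants: 6 1-[2-hydroxy-6-methoxy-4-(2-methylbut-3-yn-2-yloxy)phenyl]-3-phenylpropan-1-one
Product: 8 1-[3,6-dihydroxy-2-methoxy-4-(2-methylbut-3-yn-2-yloxy)phenyl]-3-phenylpropan-1-one, via aryl sulfate potassium salt 7 (not isolated)
Conditions: K2S2O8, NaOH (aq.), pyridine, 0 °C to rt; then HCl (aq.) to pH 1, THF, 40 °C
Reagents that add atoms: potassium peroxodisulfate (K2S2O8), [K+].[K+].[O-]S(=O)(=O)OOS(=O)(=O)[O-]
Why: Elbs persulfate oxidation, in which the phenoxide of the 2'-OH attacks the peroxide oxygen through its para carbon C5' (the only free para position) to give aryl sulfate 7, and mild acidic solvolysis of the sulfate ester should unveil the 5'-OH without touching the tertiary propargylic ether, the alkyne or the ketone.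

Step 4
Reactants: 8 1-[3,6-dihydroxy-2-methoxy-4-(2-methylbut-3-yn-2-yloxy)phenyl]-3-phenylpropan-1-one
Product: 12 flemistrictin D, via allenyl cyclohexadienone 9 (not isolated), via ortho-allenylphenol 10 (not isolated), via ortho-quinone methide 11 (not isolated)
Conditions: o-xylene (degassed), 140 °C, argon, sealed tube
Reagents that add atoms: none
Why: Heating triggers an aromatic propargyl Claisen rearrangement, a [3,3]-sigmatropic shift in which the alkyne terminus bonds to C3' while the O–CMe2 bond breaks, and the resulting allenyl cyclohexadienone 9 enolises to 10, passes a [1,5]-hydrogen shift from the freed 4'-OH to the central allene carbon to give the (Z)-ortho-quinone methide 11 and closes by oxa-6π electrocyclisation. The closest known reaction type is the thermal conversion of aryl 1,1-dimethylpropargyl ethers into 2,2-dimethyl-2H-chromenes. Ring B (the 2H-pyran) is the only ring closed: the net change of the cascade is the new C4–C4a bond, and the O1–C2 bond broken in the sigmatropic step is re-formed in the thermal disrotatory 6π electrocyclisation of the 1-oxatriene, which also restores the aromaticity of ring A. No stereocentre is formed and the C3=C4 alkene is cis because it lies in the six-membered ring. The step needs site selectivity for C3' over C5' and chromene over benzofuran formation: C5' carries a hydroxyl, so a shift to it gives a blocked dienone that can only revert, while neutral conditions and the gem-dimethyl group favour the hydrogen shift and 6π closure over a 5-exo closure. The 2'-OH stays locked in its hydrogen bond to the ketone, so the hydrogen shift and the closure should use the 4'-oxygen only.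

Compound list
1 | 5-methoxyresorcinol (5-methoxybenzene-1,3-diol) | COc1cc(O)cc(O)c1 | starting material
2 | 3-phenylpropanenitrile | N#CCCc1ccccc1 | starting material
3 | 1-(2,4-dihydroxy-6-methoxyphenyl)-3-phenylpropan-1-iminium chloride (ketiminium chloride) | COc1cc(O)cc(O)c1C(=[NH2+])CCc1ccccc1.[Cl-] | intermediate
4 | 1-(2,4-dihydroxy-6-methoxyphenyl)-3-phenylpropan-1-one (2',4'-dihydroxy-6'-methoxydihydrochalcone) | COc1cc(O)cc(O)c1C(=O)CCc1ccccc1 | intermediate
5 | 3-chloro-3-methylbut-1-yne | C#CC(C)(C)Cl | starting material
6 | 1-[2-hydroxy-6-methoxy-4-(2-methylbut-3-yn-2-yloxy)phenyl]-3-phenylpropan-1-one | COc1cc(OC(C)(C)C#C)cc(O)c1C(=O)CCc1ccccc1 | intermediate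
7 | potassium 4-hydroxy-2-methoxy-6-(2-methylbut-3-yn-2-yloxy)-3-(3-phenylpropanoyl)phenyl sulfate (aryl sulfate potassium salt) | COc1c(OS(=O)(=O)[O-])c(OC(C)(C)C#C)cc(O)c1C(=O)CCc1ccccc1.[K+] | intermediate
8 | 1-[3,6-dihydroxy-2-methoxy-4-(2-methylbut-3-yn-2-yloxy)phenyl]-3-phenylpropan-1-one (2',5'-dihydroxy-6'-methoxy-4'-(1,1-dimethylpropargyloxy)dihydrochalcone) | COc1c(O)c(OC(C)(C)C#C)cc(O)c1C(=O)CCc1ccccc1 | intermediate
9 | 2,5-dihydroxy-3-methoxy-6-(3-methylbuta-1,2-dien-1-yl)-4-(3-phenylpropanoyl)cyclohexa-2,4-dien-1-one (allenyl cyclohexadienone, racemic at the transient sp3 carbon) | O=C1C(C=C=C(C)C)C(O)=C(C(=O)CCc2ccccc2)C(OC)=C1O | intermediate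
10 | 1-[2,4,5-trihydroxy-6-methoxy-3-(3-methylbuta-1,2-dien-1-yl)phenyl]-3-phenylpropan-1-one (ortho-allenylphenol) | COc1c(O)c(O)c(C=C=C(C)C)c(O)c1C(=O)CCc1ccccc1 | intermediate
11 | (6Z)-2,5-dihydroxy-3-methoxy-6-(3-methylbut-2-en-1-ylidene)-4-(3-phenylpropanoyl)cyclohexa-2,4-dien-1-one (ortho-quinone methide) | O=C1/C(=C\C=C(C)C)C(O)=C(C(=O)CCc2ccccc2)C(OC)=C1O | intermediate
12 | flemistrictin D, 1-(5,8-dihydroxy-7-methoxy-2,2-dimethyl-2H-chromen-6-yl)-3-phenylpropan-1-one | COc1c(O)c2c(c(O)c1C(=O)CCc1ccccc1)C=CC(C)(C)O2 | target

Total step count: 4. Longest linear sequence: 4 steps (1 to 4 to 6 to 8 to 12).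

Steps most likely to fail

Step 3. The persulfate oxidation may stall at low conversion because C5' is flanked by two alkoxy groups, and the acid used to solvolyse the aryl sulfate may also cleave the tertiary propargylic aryl ether. The fallback sets out from 6 and returns at 8 without persulfate and without acid. Phenol 6 is oxidised with PhI(OCOCF3)2 in MeCN/H2O at 0 °C (phenol to para-quinone oxidation, water supplying the new oxygen at C5') to the acylquinone 3-methoxy-5-(2-methylbut-3-yn-2-yloxy)-2-(3-phenylpropanoyl)cyclohexa-2,5-diene-1,4-dione F1. F1 is reduced at once with Na2S2O4 in EtOAc/H2O to hydroquinone 8.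

Step 4. Prolonged heating may degrade the oxidation-sensitive hydroquinone, or the hydrogen shift may start from the 2'-OH and lead to closure on the wrong oxygen. The fallback sets out from 4 and returns at 12, building ring B by a condensation and not by a sigmatropic shift. Elbs oxidation of 4 (K2S2O8, aq. NaOH; then HCl), which carries no acid-labile group, should give the triol 1-(3,4,6-trihydroxy-2-methoxyphenyl)-3-phenylpropan-1-one F3 through the sulfate ester potassium 4,6-dihydroxy-2-methoxy-3-(3-phenylpropanoyl)phenyl sulfate F2. F3 is then condensed with 3-methylbut-2-enal (ethylenediammonium diacetate cat., toluene, 110 °C). Knoevenagel-type condensation at C3', the only free ring carbon, followed by oxa-6π closure through the non-chelated 4'-OH, should give 12.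

Step 1. The electrophile may also attack the carbon between the two hydroxyls, and the two regioisomeric ketones may be hard to separate. The fallback sets out from 2 and returns at 6. Nitrile 2 is condensed under the same Houben–Hoesch conditions with commercial phloroglucinol (benzene-1,3,5-triol, Oc1cc(O)cc(O)c1), whose threefold symmetry allows one product only. Hydrolysis of the ketiminium salt 3-phenyl-1-(2,4,6-trihydroxyphenyl)propan-1-iminium chloride F4 gives 3-phenyl-1-(2,4,6-trihydroxyphenyl)propan-1-one F5. Copper-catalysed O-propargylation of the most acidic 4'-OH with 5 (DBU, CuCl2·2H2O cat., MeCN, 0 °C) gives 1-[2,6-dihydroxy-4-(2-methylbut-3-yn-2-yloxy)phenyl]-3-phenylpropan-1-one F6. Methylation of one of the two equivalent ortho hydroxyls (MeI, K2CO3, acetone, rt) gives 6, the remaining hydroxyl being shielded by its hydrogen bond to the ketone.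

Further compounds
F1 | step 3 | 3-methoxy-5-(2-methylbut-3-yn-2-yloxy)-2-(3-phenylpropanoyl)cyclohexa-2,5-diene-1,4-dione | COC1=C(C(=O)CCc2ccccc2)C(=O)C=C(OC(C)(C)C#C)C1=O
F2 | step 4 | potassium 4,6-dihydroxy-2-methoxy-3-(3-phenylpropanoyl)phenyl sulfate | COc1c(OS(=O)(=O)[O-])c(O)cc(O)c1C(=O)CCc1ccccc1.[K+]
F3 | step 4 | 1-(3,4,6-trihydroxy-2-methoxyphenyl)-3-phenylpropan-1-one | COc1c(O)c(O)cc(O)c1C(=O)CCc1ccccc1
F4 | step 1 | 3-phenyl-1-(2,4,6-trihydroxyphenyl)propan-1-iminium chloride | Oc1cc(O)c(C(=[NH2+])CCc2ccccc2)c(O)c1.[Cl-]
F5 | step 1 | 3-phenyl-1-(2,4,6-trihydroxyphenyl)propan-1-one | Oc1cc(O)c(C(=O)CCc2ccccc2)c(O)c1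
F6 | step 1 | 1-[2,6-dihydroxy-4-(2-methylbut-3-yn-2-yloxy)phenyl]-3-phenylpropan-1-one | C#CC(C)(C)Oc1cc(O)c(C(=O)CCc2ccccc2)c(O)c1
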